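A direct plan would join catechol A1 to 3,5-dibromo-2-fluorobenzaldehyde A2 by SNAr to give aldehyde A3, tribrominate the hydroxylated ring to A4, transfer a 2,4-dibromophenyl group from trivalent iodine to the remaining phenol to give triaryl aldehyde A5, and end with a Dakin oxidation of CHO to OH. Its weakest steps would be the late tribromination (the 3,4,5-pattern would rest on competing directing effects in an advanced intermediate), the O-arylation (a di-ortho-substituted, electron-poor phenoxide would have to take up an ortho-bromoaryl group) and the Dakin oxidation (an electron-poor, di-ortho-substituted aryl migrates reluctantly, and the formyl group adds length without complexity).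

With ring A the terminal phenol, ring B the central tribromo ring and ring C the 2,4-dibromophenyl ring, each ether carbon C2 of rings A and B lies between an oxygen-bearing C1 and a brominated C3, the pattern of an o-quinone diazide. The route would disconnect both C2–O bonds to a diazide and a phenol: Rh2(OAc)4 expels N2 and the carbenoid carbon inserts into the phenolic O–H, re-aromatising the ring and unmasking the next OH. Two iterations (C, then B, then A) would assemble the bis-ether with all seven bromines bought in place or set under amino control, so no late bromination, no aryl transfer to a hindered phenoxide and no formyl-to-hydroxyl exchange would remain.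

Key step: step 4

Remark: the target has no stereocentre, so no step sets or scrambles one. 3,4,5-Tribromophenol is taken as a catalogue compound. The two o-quinone diazides would be kept cold, in the dark and in solution where possible, since dry diazo compounds of this class can decompose violently.

Step 1
Reactants: 1 3,4,5-tribromophenol
Product: 2 3,4,5-tribromo-2-nitrophenol
Conditions: HNO3 (65%, 1.05 equiv), AcOH, 10 °C to rt
Reagents that add atoms: nitric acid, O[N+](=O)[O-]
Why: Electrophilic aromatic nitration in which OH directs ortho/para, C4 is blocked by bromine and C2 and C6 are equivalent by symmetry, so a single mononitro isomer is expected and the nitro group then deactivates the ring against a second substitution.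

Step 2
Reactants: 2 3,4,5-tribromo-2-nitrophenol
Product: 3 2-amino-3,4,5-tribromophenol
Conditions: Na2S2O4 (5 equiv), THF/H2O, 50 °C
Reagents that add atoms: none
Why: Dithionite reduction of a nitroarene to the aniline should be chemoselective and leave the three C–Br bonds untouched, unlike catalytic hydrogenation.

Step 3
Reactants: 3 2-amino-3,4,5-tribromophenol
Product: 4 3,4,5-tribromo-6-diazocyclohexa-2,4-dien-1-one (o-quinone diazide of ring B; polar form 2,3,4-tribromo-6-oxidobenzene-1-diazonium)
Conditions: t-BuONO (1.5 equiv), AcOH/MeCN, 0 °C to rt, dark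
Reagents that add atoms: tert-butyl nitrite, CC(C)(C)ON=O
Why: Diazotisation of an o-aminophenol with an alkyl nitrite, in which the acidic o-hydroxy diazonium ion loses its phenolic proton to give the neutral diazo oxide.

Step 4
Reactants: 4 3,4,5-tribromo-6-diazocyclohexa-2,4-dien-1-one; 5 2,4-dibromophenol
Product: 6 3,4,5-tribromo-2-(2,4-dibromophenoxy)phenol
Conditions: Rh2(OAc)4 (2 mol %), 5 (3 equiv), ClCH2CH2Cl, 70 °C, slow addition of 4, dark, Ar
Reagents that add atoms: none
Why: Rh2(OAc)4 attacks the diazo carbon of 4 and expels N2 to give an electrophilic divalent-rhodium carbenoid (an o-oxido aryl cation in its polar form); the oxygen of 5 adds to this carbon to give a metal-bound oxonium ylide, and a proton shift from the oxonium oxygen to the neighbouring oxygen releases the catalyst and restores the aromatic sextet of ring B as a 2-aryloxyphenol. The closest known reaction type is the carbenoid O–H insertion of α-diazo ketones and diazoquinones with hydroxylic compounds. No ring is closed and no stereocentre is formed; the step forms the C2(ring B)–O bond and fixes the pattern of ring B, because the ether oxygen can only enter at the former diazo carbon, between C1–OH and C3–Br. The selectivity needed is O–H insertion over Wolff ring contraction, over attack of the carbenoid on a second diazide or on product 6, and over attack on an arene carbon; the metal-bound carbenoid at 70 °C in the dark should suppress the first, slow addition of 4 to an excess of 5 the second, and the electron-poor bromoarenes (para position of 5 blocked) the third. No base is present, so azo coupling of a diazonium form with the phenol is not expected.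

Step 5
Reactants: 7 2-methoxyaniline
Product: 8 2,4-dibromo-6-methoxyaniline
Conditions: NBS (2.05 equiv), MeCN, 0 °C to rt
Reagents that add atoms: N-bromosuccinimide, O=C1CCC(=O)N1Br
Why: Electrophilic aromatic bromination in which the amino group, the stronger donor, directs the two bromines to its para and its free ortho position.

Step 6
Reactants: 8 2,4-dibromo-6-methoxyaniline
Product: 9 2-amino-3,5-dibromophenol
Conditions: BBr3 (3 equiv), CH2Cl2, −78 °C to rt; then H2O, work-up at pH 7
Reagents that add atoms: none
Why: Lewis-acid cleavage of the aryl methyl ether (boron binds oxygen, bromide attacks the methyl group by SN2), with excess reagent to cover complexation by the amine and with the C–Br bonds inert.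

Step 7
Reactants: 9 2-amino-3,5-dibromophenol
Product: 10 3,5-dibromo-6-diazocyclohexa-2,4-dien-1-one (o-quinone diazide of ring A; polar form 2,4-dibromo-6-oxidobenzene-1-diazonium)
Conditions: t-BuONO (1.5 equiv), AcOH/MeCN, 0 °C to rt, dark
Reagents that add atoms: tert-butyl nitrite, CC(C)(C)ON=O
Why: Diazotisation of the o-aminophenol as in step 3, the diazonium ion giving the neutral diazo oxide by loss of the phenolic proton.

Step 8
Reactants: 6 3,4,5-tribromo-2-(2,4-dibromophenoxy)phenol; 10 3,5-dibromo-6-diazocyclohexa-2,4-dien-1-one
Product: 11 bromoiesol A, 3,5-dibromo-2-[3,4,5-tribromo-2-(2,4-dibromophenoxy)phenoxy]phenol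
Conditions: Rh2(OAc)4 (3 mol %), 6 (1.5 equiv, excess recovered), ClCH2CH2Cl, 70 °C, slow addition of 10, dark, Ar
Reagents that add atoms: none
Why: Second carbenoid O–H insertion of an o-quinone diazide, now into the OH that step 4 unmasked on ring B, so that the C2(ring A)–O bond forms at the former diazo carbon and re-aromatisation of ring A delivers the free phenol of the target without any protecting group.

Compound list
1 | 3,4,5-tribromophenol | Oc1cc(Br)c(Br)c(Br)c1 | starting material
2 | 3,4,5-tribromo-2-nitrophenol | Oc1cc(Br)c(Br)c(Br)c1[N+](=O)[O-] | intermediate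
3 | 2-amino-3,4,5-tribromophenol | Nc1c(O)cc(Br)c(Br)c1Br | intermediate
4 | 3,4,5-tribromo-6-diazocyclohexa-2,4-dien-1-one | [N-]=[N+]=C1C(=O)C=C(Br)C(Br)=C1Br | intermediate
5 | 2,4-dibromophenol | Oc1ccc(Br)cc1Br | starting material
6 | 3,4,5-tribromo-2-(2,4-dibromophenoxy)phenol | Oc1cc(Br)c(Br)c(Br)c1Oc1ccc(Br)cc1Br | intermediate
7 | 2-methoxyaniline | COc1ccccc1N | starting material
8 | 2,4-dibromo-6-methoxyaniline | COc1cc(Br)cc(Br)c1N | intermediate
9 | 2-amino-3,5-dibromophenol | Nc1c(O)cc(Br)cc1Br | intermediate
10 | 3,5-dibromo-6-diazocyclohexa-2,4-dien-1-one | [N-]=[N+]=C1C(=O)C=C(Br)C=C1Br | intermediate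
11 | bromoiesol A, 3,5-dibromo-2-[3,4,5-tribromo-2-(2,4-dibromophenoxy)phenoxy]phenol | Oc1cc(Br)cc(Br)c1Oc1cc(Br)c(Br)c(Br)c1Oc1ccc(Br)cc1Br | target

Total step count: 8. Longest linear sequence: 5 steps (steps 1, 2, 3, 4 and 8); steps 5 to 7 form the branch that joins at step 8.

Steps most likely to fail

1. Step 8. The carbenoid may be consumed by the diazide itself or by a second insertion into the newly formed phenol faster than by the hindered, hydrogen-bonded OH of 6, or the ring may contract by Wolff rearrangement. The fallback would make the same ether by aryl transfer from trivalent iodine, setting out from 8 and 6 and coming back at 11. Diazotisation and iodination of 8 (NaNO2, H2SO4; then KI) would give 1,5-dibromo-2-iodo-3-methoxybenzene F1. Oxidation with mCPBA and TsOH followed by capture with 1,3,5-trimethoxybenzene would give (2,4-dibromo-6-methoxyphenyl)(2,4,6-trimethoxyphenyl)iodonium tosylate F2. The phenoxide of 6 (K2CO3, MeCN) would take up the dibromomethoxyphenyl group to give 1,5-dibromo-3-methoxy-2-[3,4,5-tribromo-2-(2,4-dibromophenoxy)phenoxy]benzene F3, and BBr3 would free the phenol 11.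

2. Step 4. The same competing processes apply (self-reaction of the carbenoid with the diazide oxygen, further insertion into 6, ring contraction), and coupling at the open ortho carbon of 5 is also conceivable. The fallback would build the ring B catechol first, setting out from 1 and coming back at 6. Ortho-formylation of 1 (MgCl2, Et3N, paraformaldehyde, MeCN, reflux; both ortho positions are equivalent) would give 2,3,4-tribromo-6-hydroxybenzaldehyde F4. Dakin oxidation (H2O2, NaOH) would give 3,4,5-tribromobenzene-1,2-diol F5. Its more acidic O2–H, ortho and para to bromine, would be deprotonated with KOtBu (1 equiv) and arylated with (2,4-dibromophenyl)(2,4,6-trimethoxyphenyl)iodonium tosylate F6, itself made from 2,4-dibromo-1-iodobenzene, mCPBA, TsOH and 1,3,5-trimethoxybenzene.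

3. Step 1. The nitrating agent may attack C4 with loss of bromine, or oxidise the phenol to quinones. The fallback would introduce the nitrogen by azo coupling, setting out from 1 and coming back at 3. The phenoxide of 1 (aq. NaOH, 0 °C) would couple with 4-nitrobenzenediazonium tetrafluoroborate at the only open activated position to give 3,4,5-tribromo-2-[(E)-(4-nitrophenyl)diazenyl]phenol F7, and Na2S2O4 would cleave the N=N bond to give 3 directly.

Further compounds
F1 | step 8 | 1,5-dibromo-2-iodo-3-methoxybenzene | COc1cc(Br)cc(Br)c1I
F2 | step 8 | (2,4-dibromo-6-methoxyphenyl)(2,4,6-trimethoxyphenyl)iodonium tosylate | COc1cc(Br)cc(Br)c1[I+]c1c(OC)cc(OC)cc1OC.Cc1ccc(cc1)S(=O)(=O)[O-]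
F3 | step 8 | 1,5-dibromo-3-methoxy-2-[3,4,5-tribromo-2-(2,4-dibromophenoxy)phenoxy]benzene | COc1cc(Br)cc(Br)c1Oc1cc(Br)c(Br)c(Br)c1Oc1ccc(Br)cc1Br
F4 | step 4 | 2,3,4-tribromo-6-hydroxybenzaldehyde | O=Cc1c(O)cc(Br)c(Br)c1Br
F5 | step 4 | 3,4,5-tribromobenzene-1,2-diol | Oc1cc(Br)c(Br)c(Br)c1O
F6 | step 4 | (2,4-dibromophenyl)(2,4,6-trimethoxyphenyl)iodonium tosylate | COc1cc(OC)c([I+]c2ccc(Br)cc2Br)c(OC)c1.Cc1ccc(cc1)S(=O)(=O)[O-]
F7 | step 1 | 3,4,5-tribromo-2-[(E)-(4-nitrophenyl)diazenyl]phenol | Oc1cc(Br)c(Br)c(Br)c1/N=N/c1ccc(cc1)[N+](=O)[O-]
A1 | direct plan | catechol (benzene-1,2-diol) | Oc1ccccc1O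
A2 | direct plan | 3,5-dibromo-2-fluorobenzaldehyde | O=Cc1cc(Br)cc(Br)c1F
A3 | direct plan | 3,5-dibromo-2-(2-hydroxyphenoxy)benzaldehyde | O=Cc1cc(Br)cc(Br)c1Oc1ccccc1O
A4 | direct plan | 3,5-dibromo-2-(3,4,5-tribromo-2-hydroxyphenoxy)benzaldehyde | O=Cc1cc(Br)cc(Br)c1Oc1cc(Br)c(Br)c(Br)c1O
A5 | direct plan | 3,5-dibromo-2-[3,4,5-tribromo-2-(2,4-dibromophenoxy)phenoxy]benzaldehyde | O=Cc1cc(Br)cc(Br)c1Oc1cc(Br)c(Br)c(Br)c1Oc1ccc(Br)cc1Br
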